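The route is cut at the bond between C2 of the pyran-4-one ring and C1' of the 4-hydroxy-3,5-dimethoxyphenyl ring. The key step is an aerobic palladium(II)-catalysed oxidative boron-Heck arylation. It exploits the C2–H of the chromone: C2 is the β-carbon of the O1–C2=C3–C4=O vinylogous ester, so the aryl group of an unprotected syringyl pinacol boronate is delivered there, and the C2=C3 double bond is restored in the same flask. The last step therefore gives the flavone directly. Its precursors are 5,6,7,8-tetramethoxychromone, unsubstituted at C2 and built in three steps from a trimethoxylated 2-hydroxyacetophenone, and the boronate.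

Key step: step 4

Remark: the target has no stereocentre and no stereogenic axis, so it is achiral and no stereocontrol is needed; compounds 1 and 6 are taken as catalogue compounds.

Step 1
Reactants: 1 2'-hydroxy-4',5',6'-trimethoxyacetophenone
Product: 2 3'-bromo-2'-hydroxy-4',5',6'-trimethoxyacetophenone
Conditions: NBS (1.05 equiv), MeCN, 0 °C to rt
Reagents that add atoms: N-bromosuccinimide, O=C1CCC(=O)N1Br
Why: Electrophilic aromatic bromination can only go to C3', the single unsubstituted ring carbon, which is ortho to the phenol and para to the 6'-methoxy group, and NBS in MeCN at low temperature should spare the acetyl α-position.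

Step 2
Reactants: 2 3'-bromo-2'-hydroxy-4',5',6'-trimethoxyacetophenone
Product: 3 2'-hydroxy-3',4',5',6'-tetramethoxyacetophenone
Conditions: NaOMe (5 equiv, 25% in MeOH), CuCl (0.3 equiv), DMF, 110 °C; then 2 M HCl work-up
Reagents that add atoms: sodium methoxide, [Na+].[O-]C
Why: Copper(I)-catalysed Ullmann-type methanolysis of an aryl bromide ortho to a phenoxide, the reaction type that turns 5-bromovanillin into syringaldehyde, should replace bromide by methoxide while the hindered acetyl group flanked by phenoxide and methoxy stays intact.

Step 3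
Reactants: 3 2'-hydroxy-3',4',5',6'-tetramethoxyacetophenone
Product: 5 tetramethoxychromone (5,6,7,8-tetramethoxy-4H-chromen-4-one), via enaminone 4 (not isolated)
Conditions: DMF-DMA (3 equiv), toluene, 100 °C; concentrate; then conc. HCl (2 equiv), CH2Cl2, 40 °C
Reagents that add atoms: N,N-dimethylformamide dimethyl acetal (DMF-DMA), COC(OC)N(C)C
Why: Condensation of the acetyl methyl group with DMF-DMA, then acid-promoted oxa-Michael addition of the phenol and loss of dimethylamine, is the standard enaminone route to 2,3-unsubstituted chromones, and the brief mild acid treatment should not cleave the 5-methoxy group.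

Step 4
Reactants: 5 tetramethoxychromone (5,6,7,8-tetramethoxy-4H-chromen-4-one); 6 2,6-dimethoxy-4-(4,4,5,5-tetramethyl-1,3,2-dioxaborolan-2-yl)phenol
Product: 8 target flavone 4'-hydroxy-3',5,5',6,7,8-hexamethoxyflavone, via racemic flavanone 7 (not isolated)
Conditions: 6 (2.5 equiv, in portions), Pd(TFA)2 (10 mol %), 5-nitro-1,10-phenanthroline (20 mol %), O2 (1 atm), DMSO/H2O (20:1), 100 °C
Reagents that add atoms: none
Why: Transmetalation of the aryl group from boron to the cationic phenanthroline-ligated Pd(II) centre is followed by syn migratory insertion across the C2=C3 bond of the pyran-4-one ring, the aryl group going to C2 (the β-carbon of the O1–C2=C3–C4=O vinylogous ester) and palladium to C3 as the C4 enolate; protonolysis of this enolate gives flavanone 7, which the same Pd(II)/O2 system dehydrogenates through C3 palladation and β-hydride elimination of the C2–H, O2 reoxidising Pd(0). The closest known reaction type is the Pd(II)-catalysed oxidative boron-Heck (conjugate addition–dehydrogenation) arylation of chromones with arylboron reagents, which gives flavones. No ring is closed. No stereocentre remains: C2 of 7 is formed as a racemate and becomes sp2 again in the dehydrogenation. The step needs C2 over C3 regioselectivity, which the enone polarisation secures because only aryl delivery to C2 gives a stabilised palladium enolate, and it needs the free phenol to survive, which is plausible because both ortho positions carry methoxy groups and the para position carries boron or the chromone, so no site is open for oxidative phenol coupling. The flavone product, now disubstituted at C2, should not accept a second aryl group, and the excess of 6 covers losses by protodeboronation and homocoupling.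

Compound list
1 | 2'-hydroxy-4',5',6'-trimethoxyacetophenone, 1-(6-hydroxy-2,3,4-trimethoxyphenyl)ethan-1-one | CC(=O)c1c(O)cc(OC)c(OC)c1OC | starting material
2 | 3'-bromo-2'-hydroxy-4',5',6'-trimethoxyacetophenone, 1-(3-bromo-2-hydroxy-4,5,6-trimethoxyphenyl)ethan-1-one | CC(=O)c1c(O)c(Br)c(OC)c(OC)c1OC | intermediate
3 | 2'-hydroxy-3',4',5',6'-tetramethoxyacetophenone, 1-(2-hydroxy-3,4,5,6-tetramethoxyphenyl)ethan-1-one | CC(=O)c1c(O)c(OC)c(OC)c(OC)c1OC | intermediate
4 | enaminone (E)-3-(dimethylamino)-1-(2-hydroxy-3,4,5,6-tetramethoxyphenyl)prop-2-en-1-one, formed in the flask in step 3 and not isolated | CN(C)/C=C/C(=O)c1c(O)c(OC)c(OC)c(OC)c1OC | intermediate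
5 | 5,6,7,8-tetramethoxy-4H-chromen-4-one | O=c1ccoc2c(OC)c(OC)c(OC)c(OC)c12 | intermediate
6 | 2,6-dimethoxy-4-(4,4,5,5-tetramethyl-1,3,2-dioxaborolan-2-yl)phenol (4-hydroxy-3,5-dimethoxyphenylboronic acid pinacol ester) | COc1cc(B2OC(C)(C)C(C)(C)O2)cc(OC)c1O | starting material
7 | racemic flavanone 2-(4-hydroxy-3,5-dimethoxyphenyl)-5,6,7,8-tetramethoxychroman-4-one, formed in the flask in step 4 and not isolated | COc1cc(C2CC(=O)c3c(OC)c(OC)c(OC)c(OC)c3O2)cc(OC)c1O | intermediate
8 | 4'-hydroxy-3',5,5',6,7,8-hexamethoxyflavone, 2-(4-hydroxy-3,5-dimethoxyphenyl)-5,6,7,8-tetramethoxy-4H-chromen-4-one (achiral) | COc1cc(-c2cc(=O)c3c(OC)c(OC)c(OC)c(OC)c3o2)cc(OC)c1O | target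

Total step count: 4. Longest linear sequence: 4 steps (1 → 2 → 3 → 5 → 8).

Steps most likely to fail

Step 4. The free-phenol boronate may be consumed by protodeboronation, oxidative deborylation or homocoupling before it transmetalates, or the sequence may stall at the flavanone stage. The fallback masks the phenol and separates bond formation from oxidation; it sets out from 5 and 6. Benzylation of 6 (BnBr, K2CO3, DMF, rt) should give 2-[4-(benzyloxy)-3,5-dimethoxyphenyl]-4,4,5,5-tetramethyl-1,3,2-dioxaborolane F1. Redox-neutral Pd(II)-catalysed conjugate addition of F1 to 5 (Pd(TFA)2, 2,2'-bipyridine, AcOH/THF/H2O, 60 °C, no oxidant) should form the same C2–C1' bond and give racemic 2-[4-(benzyloxy)-3,5-dimethoxyphenyl]-5,6,7,8-tetramethoxychroman-4-one F2. Dehydrogenation with catalytic I2 in DMSO at 120 °C should give 2-[4-(benzyloxy)-3,5-dimethoxyphenyl]-5,6,7,8-tetramethoxy-4H-chromen-4-one F3. Hydrogenolysis (H2, 10% Pd/C, EtOAc, rt) comes back to the route at 8.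

Step 2. Hydrodebromination may compete with methoxide transfer, or the acetyl group may condense under hot methoxide. The fallback brings in the oxygen by formylation and Dakin oxidation and sets out from 1. Duff formylation (hexamethylenetetramine, TFA, 80 °C; then aq. HCl) at the only free ring position should give 3-acetyl-2-hydroxy-4,5,6-trimethoxybenzaldehyde F4. Dakin oxidation (H2O2, aq. NaOH, 0 °C, N2) should give 1-(2,3-dihydroxy-4,5,6-trimethoxyphenyl)ethan-1-one F5. Methylation of the hydroxyl that is not hydrogen-bonded to the ketone (MeI 1.05 equiv, K2CO3, acetone, rt) comes back to the route at 3.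

Step 3. The phenol may be O-methylated by hot DMF-DMA, or the peri 5-methoxy group may be lost during the acid cyclisation. The fallback uses a Claisen formylation and sets out from 3. Ethyl formate and NaH in THF (0 °C to rt) should give the cyclic hemiacetal racemic 2-hydroxy-5,6,7,8-tetramethoxychroman-4-one F6. Dehydration with catalytic TsOH in toluene at 60 °C comes back to the route at 5.

Further compounds
F1 | step 4 | 2-[4-(benzyloxy)-3,5-dimethoxyphenyl]-4,4,5,5-tetramethyl-1,3,2-dioxaborolane | COc1cc(B2OC(C)(C)C(C)(C)O2)cc(OC)c1OCc1ccccc1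
F2 | step 4 | racemic 2-[4-(benzyloxy)-3,5-dimethoxyphenyl]-5,6,7,8-tetramethoxychroman-4-one | COc1cc(C2CC(=O)c3c(OC)c(OC)c(OC)c(OC)c3O2)cc(OC)c1OCc1ccccc1
F3 | step 4 | 2-[4-(benzyloxy)-3,5-dimethoxyphenyl]-5,6,7,8-tetramethoxy-4H-chromen-4-one | COc1cc(-c2cc(=O)c3c(OC)c(OC)c(OC)c(OC)c3o2)cc(OC)c1OCc1ccccc1
F4 | step 2 | 3-acetyl-2-hydroxy-4,5,6-trimethoxybenzaldehyde | CC(=O)c1c(O)c(C=O)c(OC)c(OC)c1OC
F5 | step 2 | 1-(2,3-dihydroxy-4,5,6-trimethoxyphenyl)ethan-1-one | CC(=O)c1c(O)c(O)c(OC)c(OC)c1OC
F6 | step 3 | racemic 2-hydroxy-5,6,7,8-tetramethoxychroman-4-one | OC1CC(=O)c2c(OC)c(OC)c(OC)c(OC)c2O1
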